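## Retrosynthetic overview

1. Numbering: C1 = CO2H, ring O1–O2–C3–C4–C5–C6 (O2 on C3), chain C7=C8(Et)–C9H2–C10H(Et)–C11=C12–C13–C14. Enabling feature: C7=C8–C9–C10–C11=C12 is a 1,5-diene hung on ring carbon C6; C9 is a primary CH2 next to the C10 stereocentre, so it maps onto the carboxyl-bearing CH2 of a Claisen acid, and C8 is an unhindered sp2 carbon whose E geometry can be stored in an iodide.
2. Last C–C bond, C8–C9: nickel-electrocatalytic decarboxylative alkenylation of E-alkenyl iodide 26 (intact 1,2-dioxane) with redox-active ester 6.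
3. Acid 5: Johnson–Claisen rearrangement of (3R,4E)-hept-4-en-3-ol sets C10 and the E C11=C12 alkene.
4. The 1,2-dioxane (the only ring, formed before the coupling): 6-exo SN2 closure of a C6 hydroperoxy ketal onto the C3 mesylate (inversion, 3,4-cis), then axial alkynylation of the C6 peroxycarbenium ion, then hydrozirconation–iodination of the alkyne.
5. C3 comes from (R)-butane-1,2,4-triol and C4 from an anti-selective cuprate addition; C1 is carried as a silyl ether and oxidised last.

Key step: step 18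

Remark on the chemistry: the target is read as (3S,4S,6R,10R,7E,11E), with C3–CH2CO2H, C4–Et and C6–Et mutually cis on the ring. Metal salts that only precede aqueous work-up (zinc alkoxide of 2, lithium enolate of 11, lithium carboxylate of 5) are treated as the products themselves.

## Route

Step 1
Reactants: 1 (E)-pent-2-enal
Product: 2 (3R,4E)-hept-4-en-3-ol
Conditions: Et2Zn (1.5 equiv), (+)-3-exo-morpholinoisoborneol (5 mol%), hexane/toluene, 0 °C; aq NH4Cl
Reagents that add atoms: diethylzinc, CC[Zn]CC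
Why: Amino-alcohol-catalysed enantioselective 1,2-addition of a dialkylzinc to an enal; the ligand antipode that turns benzaldehyde into (R)-1-phenylpropan-1-ol is chosen so that the carbinol centre is set as R by catalyst control.

Step 2
Reactants: 2 (3R,4E)-hept-4-en-3-ol
Product: 4 ethyl (3R,4E)-3-ethylhept-4-enoate, via ketene acetal 3 (not isolated)
Conditions: CH3C(OEt)3 (6 equiv), EtCO2H (5 mol%), 140 °C, EtOH distilled off
Reagents that add atoms: triethyl orthoacetate, CC(OCC)(OCC)OCC
Why: Johnson–Claisen rearrangement through a chair transition state with the carbinol ethyl group equatorial; suprafacial transfer of the carbinol chirality sets C10 as R and the new alkene as E.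

Step 3
Reactants: 4 ethyl (3R,4E)-3-ethylhept-4-enoate
Product: 5 (3R,4E)-3-ethylhept-4-enoic acid
Conditions: LiOH·H2O, THF/MeOH/H2O, rt; 1 M HCl
Reagents that add atoms: lithium hydroxide, [Li+].[OH-]
Why: Ester saponification; the stereocentre is β to the carbonyl and cannot epimerise.

Step 4
Reactants: 5 (3R,4E)-3-ethylhept-4-enoic acid
Product: 6 1,3-dioxoisoindolin-2-yl (3R,4E)-3-ethylhept-4-enoate
Conditions: N-hydroxyphthalimide, N,N'-diisopropylcarbodiimide, DMAP (10 mol%), CH2Cl2, rt
Reagents that add atoms: N-hydroxyphthalimide, ON1C(=O)c2ccccc2C1=O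
Why: Carbodiimide (Steglich-type) esterification should give the redox-active ester without touching the stereocentre or the alkene.

Step 5
Reactants: 7 (R)-butane-1,2,4-triol
Product: 8 [(2R,4R)-2-(4-methoxyphenyl)-1,3-dioxan-4-yl]methanol
Conditions: 4-MeOC6H4CH(OMe)2 (1.1 equiv), camphorsulfonic acid (5 mol%), CH2Cl2, rt
Reagents that add atoms: 4-methoxybenzaldehyde dimethyl acetal, COc1ccc(cc1)C(OC)OC
Why: Thermodynamic transacetalisation favours the six-membered 1,3-dioxane with both substituents equatorial, which leaves the primary hydroxyl next to the stereocentre free; the acetal carbon equilibrates to the cis isomer.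

Step 6
Reactants: 8 [(2R,4R)-2-(4-methoxyphenyl)-1,3-dioxan-4-yl]methanol
Product: 9 (2R,4R)-2-(4-methoxyphenyl)-1,3-dioxane-4-carbaldehyde
Conditions: Dess–Martin periodinane, NaHCO3, CH2Cl2, 0 °C to rt
Reagents that add atoms: none
Why: Buffered Dess–Martin oxidation should give the α-alkoxy aldehyde without epimerisation or acetal loss.

Step 7
Reactants: 9 (2R,4R)-2-(4-methoxyphenyl)-1,3-dioxane-4-carbaldehyde
Product: 10 (1E)-1-[(2R,4R)-2-(4-methoxyphenyl)-1,3-dioxan-4-yl]pent-1-en-3-one
Conditions: (EtO)2P(O)CH2C(O)Et, LiCl, i-Pr2NEt, MeCN, rt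
Reagents that add atoms: diethyl (2-oxobutyl)phosphonate, CCC(=O)CP(=O)(OCC)OCC
Why: Horner–Wadsworth–Emmons olefination under mild amine/LiCl conditions is E-selective and should not epimerise the α-alkoxy aldehyde.

Step 8
Reactants: 10 (1E)-1-[(2R,4R)-2-(4-methoxyphenyl)-1,3-dioxan-4-yl]pent-1-en-3-one
Product: 11 (5S)-5-[(2R,4R)-2-(4-methoxyphenyl)-1,3-dioxan-4-yl]heptan-3-one
Conditions: Et2CuLi (from EtLi and CuBr·SMe2), Et2O, −78 °C; aq NH4Cl
Reagents that add atoms: ethyllithium, CC[Li]
Why: Cuprate conjugate addition to a γ-alkoxy E-enone occurs anti to the γ C–O bond (Felkin–Anh-type model with the γ-hydrogen eclipsing the alkene), which sets C4 as S, anti to the C3 oxygen.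

Step 9
Reactants: 11 (5S)-5-[(2R,4R)-2-(4-methoxyphenyl)-1,3-dioxan-4-yl]heptan-3-one
Product: 12 (2R,4R)-2-(4-methoxyphenyl)-4-[(3S)-5-methylideneheptan-3-yl]-1,3-dioxane
Conditions: Ph3PCH3Br, KOtBu, THF, 0 °C to rt
Reagents that add atoms: methyltriphenylphosphonium bromide, C[P+](c1ccccc1)(c1ccccc1)c1ccccc1.[Br-]
Why: Wittig methylenation of an unhindered dialkyl ketone; the C4 stereocentre is β to the carbonyl and is not at risk.

Step 10
Reactants: 12 (2R,4R)-2-(4-methoxyphenyl)-4-[(3S)-5-methylideneheptan-3-yl]-1,3-dioxane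
Product: 13 (3R,4S)-4-ethyl-6-methylideneoctane-1,3-diol
Conditions: pyridinium p-toluenesulfonate (10 mol%), MeOH, rt
Reagents that add atoms: none
Why: Mild acid-catalysed transacetalisation to methanol releases the 1,3-diol; the acid is too weak to protonate the 1,1-disubstituted alkene.

Step 11
Reactants: 13 (3R,4S)-4-ethyl-6-methylideneoctane-1,3-diol
Product: 14 (3R,4S)-1-[(tert-butyldiphenylsilyl)oxy]-4-ethyl-6-methylideneoctan-3-ol
Conditions: t-BuPh2SiCl (1.05 equiv), imidazole, CH2Cl2, −20 to 0 °C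
Reagents that add atoms: tert-butyl(chloro)diphenylsilane, CC(C)(C)[Si](Cl)(c1ccccc1)c1ccccc1
Why: Silylation with a bulky silyl chloride should select the primary hydroxyl over the hindered, α-branched secondary one.

Step 12
Reactants: 14 (3R,4S)-1-[(tert-butyldiphenylsilyl)oxy]-4-ethyl-6-methylideneoctan-3-ol
Product: 15 (3R,4S)-1-[(tert-butyldiphenylsilyl)oxy]-4-ethyl-6-methylideneoctan-3-yl methanesulfonate
Conditions: MsCl, Et3N, CH2Cl2, −20 °C
Reagents that add atoms: methanesulfonyl chloride, CS(=O)(=O)Cl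
Why: Mesylation of a secondary alcohol with retention; because C1 is an ether and not an ester, the sulfonate cannot be lost by β-elimination.

Step 13
Reactants: 15 (3R,4S)-1-[(tert-butyldiphenylsilyl)oxy]-4-ethyl-6-methylideneoctan-3-yl methanesulfonate
Product: 17 (3R,4S,6RS)-1-[(tert-butyldiphenylsilyl)oxy]-4-ethyl-6-hydroperoxy-6-methoxyoctan-3-yl methanesulfonate, via carbonyl oxide 16 (not isolated)
Conditions: O3, CH2Cl2/MeOH (4:1), −78 °C; N2 purge, no reductant
Reagents that add atoms: ozone, [O-][O+]=O; methanol, CO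
Why: Ozonolysis of a 1,1-disubstituted alkene in methanol (Criegee mechanism): cycloreversion gives the more substituted carbonyl oxide, which methanol traps as the hydroperoxy ketal; C6 forms as a mixture that is erased in step 16.

Step 14
Reactants: 17 (3R,4S,6RS)-1-[(tert-butyldiphenylsilyl)oxy]-4-ethyl-6-hydroperoxy-6-methoxyoctan-3-yl methanesulfonate
Product: 18 tert-butyl{2-[(3S,4S,6RS)-4,6-diethyl-6-methoxy-1,2-dioxan-3-yl]ethoxy}diphenylsilane
Conditions: KOtBu (1.1 equiv), 18-crown-6, toluene, 0 °C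
Reagents that add atoms: none
Why: Intramolecular alkylation of a hydroperoxy ketal by a secondary sulfonate, a known entry to 3-alkoxy-1,2-dioxanes; the 6-exo-tet SN2 closure inverts C3 and so turns the anti C3/C4 pair into the 3,4-cis ring.

Step 15
Reactants: 19 but-1-yne
Product: 22 potassium but-1-yn-1-yltrifluoroborate, via lithium but-1-yn-1-ide 20 (not isolated), via lithium but-1-yn-1-yl(trimethoxy)borate 21 (not isolated)
Conditions: n-BuLi, THF, −78 °C; B(OMe)3, −78 to −20 °C; aq KHF2
Reagents that add atoms: trimethyl borate, COB(OC)OC; potassium hydrogen difluoride, [K+].F[H-]F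
Why: Standard deprotonation, borylation and fluoride exchange of a terminal alkyne to the air-stable alkynyltrifluoroborate.

Step 16
Reactants: 18 tert-butyl{2-[(3S,4S,6RS)-4,6-diethyl-6-methoxy-1,2-dioxan-3-yl]ethoxy}diphenylsilane; 22 potassium but-1-yn-1-yltrifluoroborate
Product: 24 tert-butyl{2-[(3S,4S,6R)-6-(but-1-yn-1-yl)-4,6-diethyl-1,2-dioxan-3-yl]ethoxy}diphenylsilane, via peroxycarbenium ion 23 (not isolated)
Conditions: 22 (2 equiv), BF3·OEt2 (2 equiv), CH2Cl2/MeCN, −78 to −30 °C; aq NaHCO3
Reagents that add atoms: none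
Why: Proposed new method: BF3 abstracts fluoride from 22 to give the alkynyldifluoroborane, which ionises the exocyclic methoxy group of 18 to the peroxycarbenium ion 23 paired with an alkynyl(methoxy)difluoroborate that transfers the alkynyl group to C6; the closest known reaction types are the Lewis-acid substitution of cyclic peroxyketals by allylsilanes and silyl enol ethers through peroxycarbenium ions and the BF3-promoted alkynylation of ordinary ketals by potassium alkynyltrifluoroborates; the quaternary centre is set by axial attack on the half-chair that keeps the C4 ethyl pseudo-equatorial, anti to that ethyl group, which puts the small alkynyl group axial and the C6 ethyl equatorial, also the more stable arrangement.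

Step 17
Reactants: 24 tert-butyl{2-[(3S,4S,6R)-6-(but-1-yn-1-yl)-4,6-diethyl-1,2-dioxan-3-yl]ethoxy}diphenylsilane
Product: 26 tert-butyl{2-[(3S,4S,6R)-4,6-diethyl-6-[(1E)-2-iodobut-1-en-1-yl]-1,2-dioxan-3-yl]ethoxy}diphenylsilane, via alkenylzirconocene chloride 25 (not isolated)
Conditions: Cp2Zr(H)Cl (1.5 equiv), CH2Cl2, 0 °C to rt; iodine, THF, 0 °C, dark
Reagents that add atoms: iodine, [I][I]
Why: Hydrozirconation–iodination: syn addition of Zr–H, equilibrated by the slight excess of reagent to place zirconium on C8, the alkyne carbon remote from the quaternary C6, then iodinolysis with retention gives the E iodide with iodine trans to C6.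

Step 18
Reactants: 26 tert-butyl{2-[(3S,4S,6R)-4,6-diethyl-6-[(1E)-2-iodobut-1-en-1-yl]-1,2-dioxan-3-yl]ethoxy}diphenylsilane; 6 1,3-dioxoisoindolin-2-yl (3R,4E)-3-ethylhept-4-enoate
Product: 27 tert-butyl{2-[(3S,4S,6R)-6-[(1E,4R,5E)-2,4-diethylocta-1,5-dien-1-yl]-4,6-diethyl-1,2-dioxan-3-yl]ethoxy}diphenylsilane
Conditions: 6 (2 equiv), NiCl2·6H2O (20 mol%), 2,2'-bipyridine (20 mol%), AgNO3 (0.3 equiv), DMF, Mg anode, reticulated vitreous carbon cathode, undivided cell, constant current, rt
Reagents that add atoms: none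
Why: Cathodic reduction on the silver-coated carbon cathode generates low-valent (bipyridine)nickel, which inserts into the C8–I bond of 26 with retention of alkene geometry, while single-electron reduction of 6 releases CO2 and phthalimide anion and leaves the primary C9 radical; capture of that radical at nickel and reductive elimination form the C8–C9 bond. The closest known reaction type is the nickel-electrocatalytic decarboxylative alkenylation of redox-active esters with alkenyl iodides, used to assemble 1,5-dienes. No ring is closed and no stereocentre is created: C10 is adjacent to, not at, the radical centre and keeps its configuration, C7=C8 keeps the E geometry stored in the iodide, and C11=C12 is untouched. The step needs chemoselectivity for the C–I bond and the activated ester over the O–O bond, which the low cathode potential, the absence of any heteroatom β to nickel in the alkenylnickel species and the shielding of the peroxide by the quaternary C6 should secure. It also needs radical capture to outrun 3-exo closure of the homoallylic radical, which the high nickel loading and the reversibility of that closure should secure; C8 itself is unhindered because the bulky C6 lies trans to iodine.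

Step 19
Reactants: 27 tert-butyl{2-[(3S,4S,6R)-6-[(1E,4R,5E)-2,4-diethylocta-1,5-dien-1-yl]-4,6-diethyl-1,2-dioxan-3-yl]ethoxy}diphenylsilane
Product: 28 2-[(3S,4S,6R)-6-[(1E,4R,5E)-2,4-diethylocta-1,5-dien-1-yl]-4,6-diethyl-1,2-dioxan-3-yl]ethan-1-ol
Conditions: HF·pyridine, pyridine/THF, 0 °C to rt
Reagents that add atoms: none
Why: Buffered fluoride desilylation of a primary silyl ether; the non-basic conditions avoid base-induced fragmentation of the peroxide at C3–H.

Step 20
Reactants: 28 2-[(3S,4S,6R)-6-[(1E,4R,5E)-2,4-diethylocta-1,5-dien-1-yl]-4,6-diethyl-1,2-dioxan-3-yl]ethan-1-ol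
Product: 30 plakortide N, via aldehyde 29 (not isolated)
Conditions: TEMPO (20 mol%), PhI(OAc)2 (2.2 equiv), MeCN/H2O, rt
Reagents that add atoms: water, O
Why: Oxoammonium-mediated oxidation of the primary alcohol through the aldehyde hydrate to the acid, a method that leaves isolated alkenes and dialkyl peroxides alone.

## Compound list

1 | (E)-pent-2-enal | CC/C=C/C=O | starting material
2 | (3R,4E)-hept-4-en-3-ol | CC[C@@H](O)/C=C/CC | intermediate
3 | 1-ethoxy-1-{[(3R,4E)-hept-4-en-3-yl]oxy}ethene (ketene acetal, not isolated) | C=C(OCC)O[C@H](CC)/C=C/CC | intermediate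
4 | ethyl (3R,4E)-3-ethylhept-4-enoate | CC/C=C/[C@H](CC)CC(=O)OCC | intermediate
5 | (3R,4E)-3-ethylhept-4-enoic acid | CC/C=C/[C@H](CC)CC(=O)O | intermediate
6 | 1,3-dioxoisoindolin-2-yl (3R,4E)-3-ethylhept-4-enoate | CC/C=C/[C@H](CC)CC(=O)ON1C(=O)c2ccccc2C1=O | intermediate
7 | (R)-butane-1,2,4-triol | OC[C@H](O)CCO | starting material
8 | [(2R,4R)-2-(4-methoxyphenyl)-1,3-dioxan-4-yl]methanol | OC[C@H]1CCO[C@@H](c2ccc(OC)cc2)O1 | intermediate
9 | (2R,4R)-2-(4-methoxyphenyl)-1,3-dioxane-4-carbaldehyde | O=C[C@H]1CCO[C@@H](c2ccc(OC)cc2)O1 | intermediate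
10 | (1E)-1-[(2R,4R)-2-(4-methoxyphenyl)-1,3-dioxan-4-yl]pent-1-en-3-one | CCC(=O)/C=C/[C@H]1CCO[C@@H](c2ccc(OC)cc2)O1 | intermediate
11 | (5S)-5-[(2R,4R)-2-(4-methoxyphenyl)-1,3-dioxan-4-yl]heptan-3-one | CCC(=O)C[C@H](CC)[C@H]1CCO[C@@H](c2ccc(OC)cc2)O1 | intermediate
12 | (2R,4R)-2-(4-methoxyphenyl)-4-[(3S)-5-methylideneheptan-3-yl]-1,3-dioxane | C=C(CC)C[C@H](CC)[C@H]1CCO[C@@H](c2ccc(OC)cc2)O1 | intermediate
13 | (3R,4S)-4-ethyl-6-methylideneoctane-1,3-diol | C=C(CC)C[C@H](CC)[C@H](O)CCO | intermediate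
14 | (3R,4S)-1-[(tert-butyldiphenylsilyl)oxy]-4-ethyl-6-methylideneoctan-3-ol | C=C(CC)C[C@H](CC)[C@H](O)CCO[Si](c1ccccc1)(c1ccccc1)C(C)(C)C | intermediate
15 | (3R,4S)-1-[(tert-butyldiphenylsilyl)oxy]-4-ethyl-6-methylideneoctan-3-yl methanesulfonate | C=C(CC)C[C@H](CC)[C@H](OS(C)(=O)=O)CCO[Si](c1ccccc1)(c1ccccc1)C(C)(C)C | intermediate
16 | carbonyl oxide at C6 of (3R,4S)-1-[(tert-butyldiphenylsilyl)oxy]-4-ethyl-6-oxooctan-3-yl methanesulfonate (not isolated) | CCC(=[O+][O-])C[C@H](CC)[C@H](OS(C)(=O)=O)CCO[Si](c1ccccc1)(c1ccccc1)C(C)(C)C | intermediate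
17 | (3R,4S,6RS)-1-[(tert-butyldiphenylsilyl)oxy]-4-ethyl-6-hydroperoxy-6-methoxyoctan-3-yl methanesulfonate | CCC(OC)(OO)C[C@H](CC)[C@H](OS(C)(=O)=O)CCO[Si](c1ccccc1)(c1ccccc1)C(C)(C)C | intermediate
18 | tert-butyl{2-[(3S,4S,6RS)-4,6-diethyl-6-methoxy-1,2-dioxan-3-yl]ethoxy}diphenylsilane | CCC1(OC)C[C@H](CC)[C@H](CCO[Si](c2ccccc2)(c2ccccc2)C(C)(C)C)OO1 | intermediate
19 | but-1-yne | CCC#C | starting material
20 | lithium but-1-yn-1-ide (not isolated) | CCC#C[Li] | intermediate
21 | lithium but-1-yn-1-yl(trimethoxy)borate (not isolated) | CCC#C[B-](OC)(OC)OC.[Li+] | intermediate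
22 | potassium but-1-yn-1-yltrifluoroborate | CCC#C[B-](F)(F)F.[K+] | intermediate
23 | (3S,4S)-3-{2-[(tert-butyldiphenylsilyl)oxy]ethyl}-4,6-diethyl-1,2-dioxan-6-ylium (peroxycarbenium ion, not isolated) | CC[C+]1C[C@H](CC)[C@H](CCO[Si](c2ccccc2)(c2ccccc2)C(C)(C)C)OO1 | intermediate
24 | tert-butyl{2-[(3S,4S,6R)-6-(but-1-yn-1-yl)-4,6-diethyl-1,2-dioxan-3-yl]ethoxy}diphenylsilane | CCC#C[C@@]1(CC)C[C@H](CC)[C@H](CCO[Si](c2ccccc2)(c2ccccc2)C(C)(C)C)OO1 | intermediate
25 | tert-butyl{2-[(3S,4S,6R)-6-{(1E)-2-[chlorobis(cyclopentadienyl)zirconio]but-1-en-1-yl}-4,6-diethyl-1,2-dioxan-3-yl]ethoxy}diphenylsilane (not isolated) | CC/C(=C\[C@@]1(CC)C[C@H](CC)[C@H](CCO[Si](c2ccccc2)(c2ccccc2)C(C)(C)C)OO1)[Zr](Cl)(C1C=CC=C1)C1C=CC=C1 | intermediate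
26 | tert-butyl{2-[(3S,4S,6R)-4,6-diethyl-6-[(1E)-2-iodobut-1-en-1-yl]-1,2-dioxan-3-yl]ethoxy}diphenylsilane | I/C(CC)=C/[C@@]1(CC)C[C@H](CC)[C@H](CCO[Si](c2ccccc2)(c2ccccc2)C(C)(C)C)OO1 | intermediate
27 | tert-butyl{2-[(3S,4S,6R)-6-[(1E,4R,5E)-2,4-diethylocta-1,5-dien-1-yl]-4,6-diethyl-1,2-dioxan-3-yl]ethoxy}diphenylsilane | CC/C=C/[C@H](CC)C/C(=C/[C@@]1(CC)C[C@H](CC)[C@H](CCO[Si](c2ccccc2)(c2ccccc2)C(C)(C)C)OO1)CC | intermediate
28 | 2-[(3S,4S,6R)-6-[(1E,4R,5E)-2,4-diethylocta-1,5-dien-1-yl]-4,6-diethyl-1,2-dioxan-3-yl]ethan-1-ol | CC/C=C/[C@H](CC)C/C(=C/[C@@]1(CC)C[C@H](CC)[C@H](CCO)OO1)CC | intermediate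
29 | 2-[(3S,4S,6R)-6-[(1E,4R,5E)-2,4-diethylocta-1,5-dien-1-yl]-4,6-diethyl-1,2-dioxan-3-yl]acetaldehyde (not isolated) | CC/C=C/[C@H](CC)C/C(=C/[C@@]1(CC)C[C@H](CC)[C@H](CC=O)OO1)CC | intermediate
30 | plakortide N: 2-[(3S,4S,6R)-6-[(1E,4R,5E)-2,4-diethylocta-1,5-dien-1-yl]-4,6-diethyl-1,2-dioxan-3-yl]acetic acid | CC/C=C/[C@H](CC)C/C(=C/[C@@]1(CC)C[C@H](CC)[C@H](CC(=O)O)OO1)CC | target

## Step count and risks

Total step count: 20.
Longest linear sequence: 15 steps, from 7 to 30 (steps 5–14 and 16–20).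

The three steps most likely to fail:

1. Step 16 (proposed new method). After ionisation, fragmentation of the peroxycarbenium ion by carbon-to-oxygen migration, or ionisation of the ring C–O bond, may outrun alkynyl transfer. Front-side delivery inside the ion pair may also erode the facial selectivity. The fallback uses known chemistry, gives up the stereocontrol at C6, sets out from 11 and comes back at 24. But-1-ynylmagnesium bromide (from 19 and EtMgBr, THF, −78 °C) should add to ketone 11 to give the tertiary propargylic alcohol F1 as both C6 epimers. Acid methanolysis of the acetal as in step 10 should give the triol F2, silylation as in step 11 the primary silyl ether F3, and mesylation at −20 °C the secondary mesylate F4, with the tertiary hydroxyl left free. Aqueous H2O2 (50%) with catalytic H2SO4 in Et2O at 0 °C, the classical perhydrolysis of tertiary propargylic alcohols through their cations, should give the tertiary hydroperoxide F5. KOtBu/18-crown-6 as in step 14 should then close the ring with inversion at C3 to give 24 together with its C6 epimer F6, to be separated by chromatography.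

2. Step 18 (key step). Low-valent nickel or the cathode may cleave the O–O bond reductively. The homoallylic C9 radical may also undergo 3-exo closure and 1,2-vinyl shift before it is captured, which would give a branched regioisomer and erode the C11=C12 geometry. The fallback replaces the radical coupling by a two-electron alkyl–alkenyl Negishi coupling under zerovalent palladium, sets out from 5 and comes back at 27. Iododecarboxylation of 5 (PhI(OAc)2, iodine, visible light, cyclohexane), in which iodine-atom transfer to the radical is far faster than its rearrangement, should give (3E,5S)-5-(iodomethyl)hept-3-ene F7. Zinc dust with LiCl in THF should convert it into the alkylzinc iodide F8. Coupling of F8 with 26 under Pd(dppf)Cl2 (5 mol%) in THF at rt should give 27.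

3. Step 17. The hydridic zirconium reagent may reduce the O–O bond before or after it adds to the hindered alkyne, and incomplete equilibration may leave the regioisomeric alkenylzirconium. The fallback moves to a late-metal hydrometalation that uses no early-metal hydride, sets out from 24 and comes back at 26. Syn hydrostannation (Bu3SnH, PdCl2(PPh3)2 2 mol%, THF, 0 °C), with tin going to the less hindered C8, should give the alkenylstannane F9. Iododestannylation with iodine in CH2Cl2 at 0 °C should give 26 with retention.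

Further compounds
F1 | step 16 | (5RS,7S)-5-ethyl-7-[(2R,4R)-2-(4-methoxyphenyl)-1,3-dioxan-4-yl]non-3-yn-5-ol | CCC#CC(O)(CC)C[C@H](CC)[C@H]1CCO[C@@H](c2ccc(OC)cc2)O1
F2 | step 16 | (3R,4S,6RS)-4,6-diethyldec-7-yne-1,3,6-triol | CCC#CC(O)(CC)C[C@H](CC)[C@H](O)CCO
F3 | step 16 | (3R,4S,6RS)-1-[(tert-butyldiphenylsilyl)oxy]-4,6-diethyldec-7-yne-3,6-diol | CCC#CC(O)(CC)C[C@H](CC)[C@H](O)CCO[Si](c1ccccc1)(c1ccccc1)C(C)(C)C
F4 | step 16 | (3R,4S,6RS)-1-[(tert-butyldiphenylsilyl)oxy]-4,6-diethyl-6-hydroxydec-7-yn-3-yl methanesulfonate | CCC#CC(O)(CC)C[C@H](CC)[C@H](OS(C)(=O)=O)CCO[Si](c1ccccc1)(c1ccccc1)C(C)(C)C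
F5 | step 16 | (3R,4S,6RS)-1-[(tert-butyldiphenylsilyl)oxy]-4,6-diethyl-6-hydroperoxydec-7-yn-3-yl methanesulfonate | CCC#CC(OO)(CC)C[C@H](CC)[C@H](OS(C)(=O)=O)CCO[Si](c1ccccc1)(c1ccccc1)C(C)(C)C
F6 | step 16 | tert-butyl{2-[(3S,4S,6S)-6-(but-1-yn-1-yl)-4,6-diethyl-1,2-dioxan-3-yl]ethoxy}diphenylsilane | CCC#C[C@]1(CC)C[C@H](CC)[C@H](CCO[Si](c2ccccc2)(c2ccccc2)C(C)(C)C)OO1
F7 | step 18 | (3E,5S)-5-(iodomethyl)hept-3-ene | IC[C@@H](CC)/C=C/CC
F8 | step 18 | [(2S,3E)-2-ethylhex-3-en-1-yl]zinc iodide | I[Zn]C[C@@H](CC)/C=C/CC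
F9 | step 17 | tert-butyl{2-[(3S,4S,6R)-4,6-diethyl-6-[(1E)-2-(tributylstannyl)but-1-en-1-yl]-1,2-dioxan-3-yl]ethoxy}diphenylsilane | CC/C(=C\[C@@]1(CC)C[C@H](CC)[C@H](CCO[Si](c2ccccc2)(c2ccccc2)C(C)(C)C)OO1)[Sn](CCCC)(CCCC)CCCC
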